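**Plan**
Ring atoms keep the target numbering: C1 bears C7H2OBz, C2 is the alkene CH, C3–OAc, C4–OH, C5–OBz, C6–OH. The retrosynthesis cuts C2–C3 and C5–C6 together, as a [3+3] double aldol: C3–C4–C5 is a dihydroxyacetone ketone, C2–C1(C7)–C6 a 1,3-dialdehyde.
What makes this possible: C4 lies between two oxygen-bearing CH groups, so a C4 ketone makes C3 and C5 nucleophilic in turn. Tying O3 and O5 into a benzylidene acetal makes the product a 2,4-dioxabicyclo[3.3.1]nonan-9-one whose bridgehead C3–H and C5–H cannot enolise. C1 is kept quaternary as a spiro-epoxide (C1–O–C7), so the dialdehyde cannot enolise either.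
Forward: the carbocycle, the only ring of the target, closes in the key step. Then epoxide → C7 benzoate, cis-C1/C2-diol → C1=C2 alkene, acetal → C5 benzoate plus C3 acetate, C4 ketone → C4–OH.
Stereochemistry: (S)-proline sets C3, which is later inverted on purpose by acetate when the acetal is opened. The acetal bridge forces C5 cis to C3, the closed transition state of the ring closure sets C6, and C6–OH directs hydride to C4.

Key step: step 4

Remark: 1 and 3 are taken as the commercial starting materials; dialdehyde 5 is handled only in solution; ketol 10 and ketone 12 are kept away from base.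

Step 1
Reactants: 1 2-phenyl-1,3-dioxan-5-ol (1,3-O-benzylideneglycerol; cis/trans mixture)
Product: 2 2-phenyl-1,3-dioxan-5-one
Conditions: Dess–Martin periodinane, CH2Cl2, 0 °C → rt
Reagents that add atoms: none
Why: Dess–Martin oxidation of the secondary alcohol is neutral and should spare the benzylidene acetal; the carbinol stereocentre disappears, no new one forms, and the readily hydrated ketone is used without storage.

Step 2
Reactants: 3 2-methylidenepropane-1,3-diol
Product: 4 [2-(hydroxymethyl)oxiran-2-yl]methanol
Conditions: mCPBA, CH2Cl2, 0 °C → rt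
Reagents that add atoms: mCPBA, OOC(=O)c1cccc(Cl)c1
Why: Prilezhaev epoxidation of the 1,1-disubstituted alkene, helped by hydrogen bonding to the two allylic hydroxyl groups, should give the achiral epoxy diol.

Step 3
Reactants: 4 [2-(hydroxymethyl)oxiran-2-yl]methanol
Product: 5 oxirane-2,2-dicarbaldehyde
Conditions: Dess–Martin periodinane (2.4 equiv), CH2Cl2, 0 °C → rt; filtered; solvent exchanged for DMSO; used at once
Reagents that add atoms: none
Why: twofold Dess–Martin oxidation of the primary alcohols without base should give the dialdehyde, which has no α-hydrogen (no enolisation, no β-elimination) but is expected to hydrate and oligomerise, hence its use in solution.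

Step 4
Reactants: 2 2-phenyl-1,3-dioxan-5-one; 5 oxirane-2,2-dicarbaldehyde
Product: 7 bicyclic epoxy diol ketone 6,8-dihydroxy-3-phenylspiro[2,4-dioxabicyclo[3.3.1]nonane-7,2′-oxiran]-9-one (target numbering: C3 S; O3 and O5 bridged by the benzylidene carbon with phenyl exo; C2–OH and the epoxide oxygen on C1 on the face of O3; C6–OH on the opposite face; C4 ketone), via mono-aldol adduct 6 (not isolated)
Conditions: (S)-proline (0.3 equiv), DMSO, 4 °C → rt
Reagents that add atoms: none
Why: Proposed new method: the (S)-proline enamine of 2 should add to one formyl group of 5 through the carboxylic-acid-bridged chair transition state of proline aldol additions (giving 6), and a second enamine on the remaining CH2 next to the ketone should then add to the other formyl group within the molecule; the closest known reaction types are proline aldol additions of 1,3-dioxan-5-ones to α-branched aldehydes and Hajos–Parrish-type aldolisations or α,α′-annulations of ketone enamines to bicyclo[3.3.1]nonanones, which have not been joined on a 1,3-dialdehyde. The ring closure is a 6-(enolendo)-exo-trig aldol addition that makes the carbocycle C1–C6 as the second ring of a 2,4-dioxabicyclo[3.3.1]nonane. C3 is set by the proline carboxyl group, which brings the aldehyde to one enamine face (S at C3); C2–OH comes out anti to O3 from the E-enamine in that chair; C1 follows from polar Felkin–Anh attack anti to the epoxide C–O bond (epoxide oxygen cis to C2–OH); and the acetal carbon keeps phenyl exo because axial attack on the half-chair enamine puts the new bond trans to it. C5 must be cis to C3 for the one-carbon acetal bridge to span both oxygens, and C6–OH is placed trans to O5 because the hydrogen-bonded closed transition state holds the formyl oxygen next to the enamine nitrogen. The step needs cross-aldol over self-aldol reaction, ring closure over a second intermolecular addition, and a ketol that survives: 5 has no α-hydrogen, the second addition is intramolecular, C1 is quaternary, and the bridgehead hydrogens at C3 and C5 cannot enolise, so dehydration and aromatisation have no path.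

Step 5
Reactants: 7 bicyclic epoxy diol ketone
Product: 8 (6,7,8-trihydroxy-9-oxo-3-phenyl-2,4-dioxabicyclo[3.3.1]nonan-7-yl)methyl benzoate (target numbering: tertiary C1–OH and C2–OH cis on the face of O3; C6–OH trans; C7 benzoate)
Conditions: PhCO2H, Ti(OiPr)4, CH2Cl2, rt
Reagents that add atoms: benzoic acid, OC(=O)c1ccccc1
Why: titanium-alkoxide-assisted opening of a 2,3-epoxy alcohol by a carboxylic acid should occur at the distal, primary epoxide carbon C7 (either flanking hydroxyl can bind the metal), with retention at C1, so the new tertiary C1–OH stays cis to C2–OH and C7 already carries its benzoate.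

Step 6
Reactants: 8 triol benzoate
Product: 9 cyclic thionocarbonate of the cis C1/C2-diol of 8 (C6–OH free)
Conditions: 1,1′-thiocarbonyldiimidazole, DMAP (cat.), toluene, 60 °C
Reagents that add atoms: 1,1′-thiocarbonyldiimidazole, S=C(n1ccnc1)n1ccnc1
Why: a cyclic thionocarbonate needs a cis-1,2-diol, and only C1–OH/C2–OH are cis (C6–OH is trans-diaxial to C1–OH), so the ring closure itself should tell C2 from C6.

Step 7
Reactants: 9 cyclic thionocarbonate
Product: 10 [(1R,3R,5S,8S)-8-hydroxy-9-oxo-3-phenyl-2,4-dioxabicyclo[3.3.1]non-6-en-7-yl]methyl benzoate (target numbering: C1=C2 alkene; C6–OH; C4 ketone; O3/O5 acetal)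
Conditions: 1,3-dimethyl-2-phenyl-1,3,2-diazaphospholidine, THF, 40 °C
Reagents that add atoms: none
Why: Corey–Winter olefination (mild diazaphospholidine variant) should remove the thionocarbonate by stereospecific syn-elimination to give the C1=C2 alkene without base, which matters because ketol 10 could undergo retro-aldol opening; no new stereocentre forms.

Step 8
Reactants: 10 bicyclic ene ketol
Product: 12 [(3R,5R,6S)-3-(acetyloxy)-5-(benzoyloxy)-6-hydroxy-4-oxocyclohex-1-en-1-yl]methyl benzoate, via benzoxonium tetrafluoroborate 11 (not isolated)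
Conditions: Ph3C+ BF4−, CH2Cl2, rt; then KOAc, AcOH, rt
Reagents that add atoms: potassium acetate, CC(=O)[O-].[K+]
Why: hydride abstraction from the acetal C–H by the trityl cation should give the 2-phenyl-1,3-dioxan-2-ylium ion 11, which acetate opens in a Prévost-type SN2 attack at the allylic, ketone-activated C3 with inversion (C3–OAc trans to C5–OBz), so the acetal carbon becomes the C5 benzoate; the acidic medium keeps C6–OH from closing an epoxide onto C5 and keeps 12 from enolising.

Step 9
Reactants: 12 acetoxy benzoyloxy ketone
Product: 13 [(3R,4S,5R,6S)-3-(acetyloxy)-5-(benzoyloxy)-4,6-dihydroxycyclohex-1-en-1-yl]methyl benzoate (CNP0169028.1)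
Conditions: Me4N+ BH(OAc)3−, AcOH/MeCN, −30 °C
Reagents that add atoms: none
Why: Evans–Saksena-type intramolecular hydride delivery from boron bound to C6–OH should reduce the ketone from the face of that hydroxyl group, giving C4–OH anti (trans) to C6–OH and cis to C5–OBz under acidic conditions that do not move the esters.

**Compound list**
1 | 2-phenyl-1,3-dioxan-5-ol (cis/trans mixture; neither centre is kept) | OC1COC(OC1)c1ccccc1 | starting material
2 | 2-phenyl-1,3-dioxan-5-one | O=C1COC(OC1)c1ccccc1 | intermediate
3 | 2-methylidenepropane-1,3-diol | C=C(CO)CO | starting material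
4 | [2-(hydroxymethyl)oxiran-2-yl]methanol | OCC1(CO)CO1 | intermediate
5 | oxirane-2,2-dicarbaldehyde | O=CC1(C=O)CO1 | intermediate
6 | (2R)-2-{(R)-hydroxy[(2S,4S)-5-oxo-2-phenyl-1,3-dioxan-4-yl]methyl}oxirane-2-carbaldehyde (mono-aldol adduct) | O=C1CO[C@H](c2ccccc2)O[C@H]1[C@@H](O)[C@@]1(C=O)CO1 | intermediate (not isolated)
7 | 6,8-dihydroxy-3-phenylspiro[2,4-dioxabicyclo[3.3.1]nonane-7,2′-oxiran]-9-one; C3 S, phenyl exo, C2–OH and epoxide O cis to O3, C6–OH trans to O5 | O=C1[C@@H]2[C@@H](O)[C@]3(CO3)[C@H](O)[C@H]1O[C@H](c1ccccc1)O2 | intermediate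
8 | (6,7,8-trihydroxy-9-oxo-3-phenyl-2,4-dioxabicyclo[3.3.1]nonan-7-yl)methyl benzoate; C1–OH/C2–OH cis, C6–OH trans | O=C1[C@@H]2[C@@H](O)[C@](O)(COC(=O)c3ccccc3)[C@H](O)[C@H]1O[C@H](c1ccccc1)O2 | intermediate
9 | cyclic C1,C2-thionocarbonate of 8 | O=C1[C@@H]2[C@H]3OC(=S)O[C@@]3(COC(=O)c3ccccc3)[C@H](O)[C@H]1O[C@H](c1ccccc1)O2 | intermediate
10 | [(1R,3R,5S,8S)-8-hydroxy-9-oxo-3-phenyl-2,4-dioxabicyclo[3.3.1]non-6-en-7-yl]methyl benzoate | O=C1[C@@H]2C=C(COC(=O)c3ccccc3)[C@H](O)[C@H]1O[C@H](c1ccccc1)O2 | intermediate
11 | 2-phenyl-1,3-dioxan-2-ylium (benzoxonium) tetrafluoroborate derived from 10 | O=C1[C@@H]2C=C(COC(=O)c3ccccc3)[C@H](O)[C@H]1O[C+](c1ccccc1)O2.F[B-](F)(F)F | intermediate (not isolated)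
12 | [(3R,5R,6S)-3-(acetyloxy)-5-(benzoyloxy)-6-hydroxy-4-oxocyclohex-1-en-1-yl]methyl benzoate | CC(=O)O[C@@H]1C=C(COC(=O)c2ccccc2)[C@H](O)[C@@H](OC(=O)c2ccccc2)C1=O | intermediate
13 | [(3R,4S,5R,6S)-3-(acetyloxy)-5-(benzoyloxy)-4,6-dihydroxycyclohex-1-en-1-yl]methyl benzoate | CC(=O)O[C@@H]1C=C(COC(=O)c2ccccc2)[C@H](O)[C@@H](OC(=O)c2ccccc2)[C@H]1O | target

**Step count and risks**
Total steps: 9. Longest linear sequence: 8 steps (3 → 4 → 5 → 7 → 8 → 9 → 10 → 12 → 13).

Step 4 (most at risk). The sequence may stall after the first aldol addition, through slow enamine formation on the hindered ketone, retro-aldol reaction, or alkylation of the amine by the epoxide. Facial control in the ring closure, or the choice between the two formyl groups (C1 configuration), may also be poor. The fallback makes the two bonds one after the other with known chemistry; it sets out from 2 and 5 and comes back at 7. The proline-catalysed cross-aldol addition of 2 to 5, a known reaction type for 1,3-dioxan-5-ones and α-branched aldehydes, is run at 4 °C with 5 in excess and stopped at 6. Compound 6 is isolated as its triethylsilyl ether, the silyl-protected mono-aldol adduct F1 (TESCl, imidazole, DMF). Kinetic deprotonation on the CH2 side of the ketone (LiN(SiMe3)2, THF, −78 °C) should give the lithium enolate, which adds to the formyl group within the molecule through a lithium-bridged closed transition state, a classical intramolecular aldol addition. This gives the bicyclic ketol silyl ether F2. HF·pyridine then frees C2–OH and the route is rejoined at 7.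

Step 8. Acetate may add to the cationic acetal carbon, giving an orthoester that hydrolyses to cis-hydroxy esters without inversion. Hydride may be taken from another position, or the unbridged ketone may enolise and eliminate. The fallback replaces the one-pot oxidative opening by a protecting-group sequence; it sets out from 10 and comes back at 13. Hydroxyl-directed reduction of the bicyclic ketone (Me4N+ BH(OAc)3−, AcOH/MeCN) should give the bicyclic 4,6-diol F3. Both hydroxyl groups are silylated (TBSOTf, 2,6-lutidine) to give the bis-silyl ether F4. Aqueous acetic acid removes the benzylidene group to give the 3,5-diol F5. A Mitsunobu reaction with acetic acid (PPh3, DIAD) should invert the allylic C3–OH selectively, since C5–OH is flanked by two silyl ethers, giving the C3 acetate F6. Benzoylation (BzCl, DMAP, pyridine) gives the C5 benzoate F7, and HF·pyridine removes both silyl groups to give 13.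

Step 6. Ring closure onto the hindered tertiary C1–OH may fail, or C6–OH may be thiocarbonylated instead. A wrong configuration at C1 from step 4 would also send the elimination to the C6 side. The fallback uses a radical transposition that does not depend on the C1 configuration; it sets out from 7 and comes back at 10. Phenoxythiocarbonylation of the equatorial C2–OH (PhOC(S)Cl, pyridine) gives the C2 thionocarbonate F8; its selectivity over the axial C6–OH is itself uncertain. Bu3SnH/AIBN generates the C2 radical, which opens the adjacent epoxide; this oxiranylcarbinyl fragmentation is a known way to turn 2,3-epoxy alcohols into transposed allylic alcohols. The product is the C1=C2 alkene with free C7–OH, allylic alcohol F9. Selective benzoylation of the primary hydroxyl group (BzCl, 2,4,6-collidine, −40 °C) gives 10.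

**Further compounds**
F1 | step 4 | 2-O-triethylsilyl ether of mono-aldol adduct 6 | O=C1CO[C@H](c2ccccc2)O[C@H]1[C@@H](O[Si](CC)(CC)CC)[C@@]1(C=O)CO1
F2 | step 4 | 2-O-triethylsilyl ether of bicyclic ketol 7 | O=C1[C@@H]2[C@@H](O[Si](CC)(CC)CC)[C@]3(CO3)[C@H](O)[C@H]1O[C@H](c1ccccc1)O2
F3 | step 8 | bicyclic 4,6-diol from reduction of 10 (C4–OH cis to O3/O5, C6–OH trans) | O[C@H]1[C@@H]2C=C(COC(=O)c3ccccc3)[C@H](O)[C@H]1O[C@H](c1ccccc1)O2
F4 | step 8 | 4,6-bis-O-(tert-butyldimethylsilyl) ether of F3 | CC(C)(C)[Si](C)(C)O[C@H]1[C@@H]2C=C(COC(=O)c3ccccc3)[C@H](O[Si](C)(C)C(C)(C)C)[C@H]1O[C@H](c1ccccc1)O2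
F5 | step 8 | 3,5-diol after removal of the benzylidene group (C3–OH and C5–OH cis) | O[C@H]1C=C(COC(=O)c2ccccc2)[C@H](O[Si](C)(C)C(C)(C)C)[C@@H](O)[C@H]1O[Si](C)(C)C(C)(C)C
F6 | step 8 | C3 acetate with inverted C3, C5–OH free | CC(=O)O[C@@H]1C=C(COC(=O)c2ccccc2)[C@H](O[Si](C)(C)C(C)(C)C)[C@@H](O)[C@H]1O[Si](C)(C)C(C)(C)C
F7 | step 8 | 4,6-bis-O-(tert-butyldimethylsilyl) ether of 13 | CC(=O)O[C@@H]1C=C(COC(=O)c2ccccc2)[C@H](O[Si](C)(C)C(C)(C)C)[C@@H](OC(=O)c2ccccc2)[C@H]1O[Si](C)(C)C(C)(C)C
F8 | step 6 | C2 O-phenyl thionocarbonate of 7 | O=C1[C@@H]2[C@@H](OC(=S)Oc3ccccc3)[C@]3(CO3)[C@H](O)[C@H]1O[C@H](c1ccccc1)O2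
F9 | step 6 | bicyclic ene diol with free C7–OH and C6–OH | O=C1[C@@H]2C=C(CO)[C@H](O)[C@H]1O[C@H](c1ccccc1)O2
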